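**Assumptions and remarks**

- Rings are lettered A to F along the chain. Ring positions are written as letter, hyphen, number (for example D-4). Ring A is numbered so that A-4 carries the ether oxygen and A-1 is para to it. In rings B to F, position 1 is the carbon bonded to the oxygen coming from the preceding ring and position 4 is para to it.
- Compounds 1, 2, 6 and 7 are taken to be catalogue chemicals.
- Compared ring by ring, the two precursors of the key step, tetramer 5 and the target agree in constitution. Tetramer 5 is rings A to D of the target with nine hydroxyls as methyl ethers and the hydroxyl on D-4 free.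
- Step 1 joins one molecule of 1 to three molecules of 2, and no more. The three molecules of 2 are entered one by one among the reactants, and the second and third are named once more on the reagent line of that step because they add their atoms to a chain that already exists.
- Two points of design were strengthened. In the key step the acid is fed in three one-equivalent portions together with a hindered pyridine base into a dry undivided cell. Loss of CO2 is then fast, the cathode regenerates the base, the chain can be checked after each portion, and acid-terminated self-coupling products can be washed out with bicarbonate. Rings E and F are brought in as aryl bromide 8, one step from two catalogue compounds, rather than as an ortho-silyl aryl triflate for an aryne coupling, which would cost about four more steps; the aryne coupling is kept as a fallback.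

## Structural features

The target (C36H26O19) is a linear chain of six benzene rings joined by five diaryl ether oxygens and carrying fourteen free phenolic hydroxyls; it has no stereocentre, so no stereochemistry has to be set. Ring A is a 2,4,6-trihydroxyphenyl group bound through A-4, rings B to E are 3,5-dihydroxy-1,4-phenylene units, and ring F is a 3,4,5-trihydroxyphenyl group bound through F-1. Every ether oxygen joins a carbon lying between two oxygen-bearing carbons (A-4, B-4, C-4, D-4, E-4) to a carbon lying between two CH groups (B-1, C-1, D-1, E-1, F-1), so the five linkages are the same head-to-tail bond repeated. The fragile part is the free polyphenol itself: its hydroxyhydroquinone- and pyrogallol-type rings are oxidised by air to quinones, above all in base, which is why all hydroxyls travel as methyl ethers and are set free last, in acid and without oxygen. The real difficulty is threefold: five electron-rich diaryl ethers whose oxygen sits between two ortho substituents and which offer no activating group for nucleophilic aromatic substitution, control of chain length, and a fourteen-fold deprotection. The key step exploits the fact that rings B, C and D are syringyl units: in each the oxygen on position 4 is flanked by methoxy groups on positions 3 and 5 and position 1 is the para carbon, so a phenoxyl oxygen can bond to position 1 of a 4-hydroxy-3,5-dimethoxybenzoate with loss of the carboxyl group, while carbon–carbon coupling finds no free ortho or para position.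

## Logic of the disconnections

**10 from 9.** The fourteen oxygen–methyl bonds are cut last. Methyl ethers are the spectator groups that the oxidative coupling needs (they block the ortho positions and are inert at the anode), and all four starting materials carry them already. The gain is that protection costs no step and deprotection costs one. The demand on the forward step is exhaustive cleavage of alkyl aryl ethers without touching the five diaryl ethers, and isolation of an air-sensitive polyphenol.

**9 from 5 and 8.** The bond between the oxygen on D-4 and E-1 is cut. This leaves exactly the tetramer that the key step produces and a two-ring electrophile of defined constitution, so the last two rings arrive as one piece and cannot add to the statistical spread of step 1. Extending 5 by two further oxidative additions of 2 was considered and set aside for that reason. The gain is a convergent 4 + 2 union. The demand is O-arylation of a phenol flanked by two methoxy groups with an unactivated aryl bromide; E-1 itself lies between two CH groups, so the steric burden is on the nucleophile only.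

**8 from 6 and 7.** The bond between the oxygen on E-4 and F-1 is cut. Both pieces are purchasable, and the bromine needed later on E-1 is already in 6. The demand is chemoselectivity: the carbon–iodine bond of 7 must react while the carbon–bromine bond of 6 and of 8 stays intact.

**5 from 1 and three molecules of 2, by way of 4 and 3.** The bonds from the oxygens on C-4, B-4 and A-4 to D-1, C-1 and B-1 are cut in turn; each cut returns a carboxyl group to the carbon that loses its oxygen and a hydroxyl to the other partner. All three bonds are of the same kind and each product phenol is the substrate for the next coupling, so one operation can form all three. The gain is the largest of the route: four rings from two catalogue compounds in one step. The demand is O–C(para) coupling only, cross-coupling in preference to self-coupling of 2, and a stop after three additions, which stoichiometry can only bias and not enforce.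

## Other disconnections considered

Alternative 1: The cut is at the twelve carbon–oxygen bonds on positions 3 and 5 of every ring: each hydroxyl is traced back to a formyl group, giving dodeca-aldehyde A2 (position 1 of ring A and position 4 of ring F as methyl ethers). In A2 every ether carbon at position 4 lies between two formyl groups, so the five diaryl ethers can in turn be cut by nucleophilic aromatic substitution, for example with fluoro dialdehyde A3 as the repeating unit. The forward key step is a twelvefold Dakin oxidation (mCPBA, aryl migration, then methanolysis) that should give A1, which still needs cleavage of two methyl ethers.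
- In its favour: chain length is fixed by construction, which is better than the statistical growth of the chosen plan. The hindered ether carbons are activated for substitution exactly where the chosen plan must rely on copper. Only two methyl ethers instead of fourteen remain at the end, which is also better.
- Against it: aryl migration in a Dakin oxidation needs an electron-rich ring, whereas each ring of A2 starts with two formyl groups and only ether donors, so hydride migration is expected to compete, above all for the first formyl group on each ring. Twelve such events must succeed on one molecule. The unmasked hydroxyhydroquinone-type rings then stand in excess peracid and are likely to be oxidised further.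
- Comparison: on structure the plans are equal, since neither has stereochemistry to control. On mechanism, Alternative 1 has predictable polar ether formation but a much less dependable final oxidation; the chosen plan has a dependable deprotection but a statistical coupling. On step economy the chosen plan (four steps) is clearly ahead, because A2 has to be assembled from A3 by five successive substitutions and capped at both ends before the oxidation.

Alternative 2: The cut goes through ring C itself, at the bonds C-2/C-3 and C-1/C-6. The forward step is a Danheiser benzannulation: cyclobutenone A5, which carries rings D to F on the oxygen at its sp3 carbon, is heated with aryl ethynyl ether A6, the ethynyl ether of 3. The cascade (four-electron electrocyclic opening of A5, [2+2] cycloaddition in which the carbonyl carbon bonds to the terminal alkyne carbon, a second four-electron opening, a six-electron closure and tautomerisation) should give A4, with C-3 as free hydroxyl and C-5 as ethyl ether. Atom mapping of this cascade places the oxygen of ring D on C-4, between the new hydroxyl and the ethoxy group, as the 4-aryloxy-3-ethoxy substitution of A5 requires.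
- In its favour: the union is convergent (two rings plus three rings while the sixth is made). The regiochemistry follows from the polarity of the two partners. Both flanked oxygens of ring C are in place before the ring exists, so no hindered phenol has to be arylated there, and chain length is unambiguous. On these points it is the equal or the better of the chosen plan.
- Against it: A5 and A6 are themselves oligo(aryl ethers) whose other four ether bonds must still be made by Ullmann-type chemistry. A6 is an acid- and heat-sensitive ynol ether of a flanked phenol. A5 belongs to a little-explored and probably elimination-prone class. Each needs several steps. The differentiated hydroxyl and ethoxy groups on ring C bring no benefit, since everything is dealkylated at the end as in the chosen plan.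
- Comparison: on structure it addresses the central ring elegantly. On mechanism a pericyclic cascade is more predictable in constitution than a radical oligomerisation. On step economy it would take well over ten steps against four.

Alternative 3: The cut is at the bonds E-2/E-3 and E-5/E-6. Ring E is traced back to the three carbons of malonate A9 (E-3, E-4, E-5, with the ring F ether already on E-4) and to the chain of glutaconate A8 (E-2, E-1, E-6, with the A-to-D chain on the enol ether oxygen). The forward step is a NaH-mediated double Claisen condensation (intermolecular acylation, then Dieckmann-type closure and enolisation) that should give A7 as a 3,5-dihydroxy-2,6-diester. A7 then needs ester hydrolysis, double decarboxylation and global demethylation.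
- In its favour: both flanked ether bonds of ring E (D-4 to E-1 and E-4 to F-1) are made before the ring exists, by conjugate addition and by alkylation of phenoxides, so the difficult arylation of step 3 is avoided. This is the point on which it is better than the chosen plan. Condensation of a malonate with an acetonedicarboxylate equivalent to a phloroglucinol is classical.
- Against it: A8 has to be made from 5, so the alternative does not remove the key step but only replaces steps 2 and 3. The methine of A9 is the most acidic position present, and its enolate deactivates both ester carbonyls as electrophiles. The anion of A9 or of A8 can add to position 3 of A8 and expel the phenoxide of 5 by addition–elimination. Two ester groups must afterwards be removed from a crowded, electron-rich ring.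
- Comparison: on structure it is equal (no stereochemistry, the same protecting groups). On mechanism it trades a hindered copper coupling for a condensation between two stabilised anions with an obvious fragmentation pathway. On step economy it is longer by at least four steps after 5.

Key step: step 1

## Route

Step 1
Reactants: 1 2,4,6-trimethoxyphenol; 2 syringic acid (first molecule, source of ring B); 2 syringic acid (second molecule, source of ring C); 2 syringic acid (third molecule, source of ring D)
Product: 5 tetramer phenol 4-{4-[2,6-dimethoxy-4-(2,4,6-trimethoxyphenoxy)phenoxy]-2,6-dimethoxyphenoxy}-2,6-dimethoxyphenol (rings A to D; free hydroxyl on D-4), via dimer phenol 3 (not isolated), via trimer phenol 4 (not isolated)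
Conditions: undivided cell, graphite anode, Pt cathode, constant current (about 3 mA cm−2), n-Bu4NBF4 (0.1 M), dry MeCN/CH2Cl2 4:1, 3 Å MS, Ar, 20 °C; 2 in three portions of 1.0 equiv, each with 2,6-lutidine (1 equiv) in MeCN, fed by syringe pump at the rate of charge passed (2.1 F per mol of 2), HPLC check after each portion; aq. NaHCO3 wash; SiO2 chromatography
Reagents that add atoms: syringic acid, second molecule of 2 entered above, SMILES COc1cc(C(=O)O)cc(OC)c1O; syringic acid, third molecule of 2 entered above, SMILES COc1cc(C(=O)O)cc(OC)c1O
Why: Anodic proton-coupled oxidation turns each phenol into its phenoxyl radical; the chain-end radical (from 1, then 3, then 4) bonds through oxygen to position 1 of the radical of the first, second and third molecule of 2 in turn, and each resulting 4-aryloxy-4-carboxycyclohexa-2,5-dienone loses CO2 and rearomatises to the next flanked phenol, which re-enters the cycle (capture of the phenoxonium ion of 2 by the chain phenol would lead to the same adduct). The protons are discharged as H2 at the cathode, so one molecule of 1 and three molecules of 2 give 5, three CO2 and three H2 at two faradays per mole of bond and without a chemical oxidant. The closest known reaction type is the oxidative coupling polymerisation of 2,6-disubstituted phenols to poly(1,4-phenylene oxide)s, with the decarboxylative polymerisation of syringic acid and the anodic polymerisation of 2,6-dialkylphenols as direct models. No ring is closed and no stereocentre is formed. O–C rather than C–C coupling is secured by the substrates, since every ortho and para carbon of 1, 2, 3 and 4 is substituted and the O–C(para) self-adducts of chain-end radicals are quinone ketals that revert. Cross-coupling rather than self-coupling of 2 is favoured by the slow feed, and self-coupled chains keep a carboxyl group and are removed by the NaHCO3 wash. Chain length is not selected chemically: with equally reactive chain ends a Poisson-type spread centred on three additions is expected, so only a minor share of the chains should stop at 5, which is separated by chromatography while the shorter chains 3 and 4 recovered there can be resubmitted with two or one further molecules of 2. Water and alcohols are excluded because they would intercept the oxidised species at the para carbon and lead to 2,6-dimethoxy-1,4-benzoquinone.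

Step 2
Reactants: 6 4-bromo-2,6-dimethoxyphenol; 7 5-iodo-1,2,3-trimethoxybenzene, 1.5 equiv
Product: 8 5-bromo-1,3-dimethoxy-2-(3,4,5-trimethoxyphenoxy)benzene (rings E and F; bromine on E-1)
Conditions: CuI (10 mol %), picolinic acid (20 mol %), K3PO4 (2 equiv), DMSO, 80 °C, Ar
Reagents that add atoms: none
Why: Ullmann diaryl ether synthesis with a ligand system established for 2,6-disubstituted phenols; the carbon–iodine bond of 7 reacts far faster with the copper phenoxide than any carbon–bromine bond, the bromide of 6 is further deactivated as a para-phenoxide, and the excess of 7 keeps the bromide of 8 from competing.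

Step 3
Reactants: 5 tetramer phenol; 8 5-bromo-1,3-dimethoxy-2-(3,4,5-trimethoxyphenoxy)benzene, 1.5 equiv
Product: 9 tetradecamethyl ether of the target, 5-{4-[4-(4-{2,6-dimethoxy-4-(2,4,6-trimethoxyphenoxy)phenoxy}-2,6-dimethoxyphenoxy)-2,6-dimethoxyphenoxy]-2,6-dimethoxyphenoxy}-1,2,3-trimethoxybenzene
Conditions: CuI (20 mol %), picolinic acid (40 mol %), K3PO4 (2 equiv), degassed DMSO, 100 °C, Ar
Reagents that add atoms: none
Why: Ullmann diaryl ether synthesis that forms the bond from the oxygen on D-4 to E-1; the bromide of 8 sits between two CH groups and is the only halide present, 5 offers a single nucleophilic site, and the copper/picolinic acid system is the known remedy for phenols flanked by two ortho substituents; oxygen is excluded because the phenoxide of 5 is easily oxidised.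

Step 4
Reactants: 9 tetradecamethyl ether of the target
Product: 10 target, 5-{4-[4-(4-{2,6-dihydroxy-4-(2,4,6-trihydroxyphenoxy)phenoxy}-2,6-dihydroxyphenoxy)-2,6-dihydroxyphenoxy]-2,6-dihydroxyphenoxy}benzene-1,2,3-triol
Conditions: BBr3 (1 M in CH2Cl2, 3 equiv per OMe), CH2Cl2, −78 to 20 °C; degassed H2O, 0 °C; reversed-phase HPLC (H2O/MeCN, 0.1% HCO2H) under Ar
Reagents that add atoms: none
Why: Lewis-acid cleavage of alkyl aryl ethers: boron binds each methoxy oxygen and bromide attacks the methyl carbon by SN2, whereas the diaryl ether oxygens have no sp3 carbon to be attacked and survive; hydrolysis of the aryl borates under acidic, oxygen-free conditions releases the fourteen phenols.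

## Compound list

1 | 2,4,6-trimethoxyphenol | COc1cc(OC)c(O)c(OC)c1 | starting material
2 | syringic acid (4-hydroxy-3,5-dimethoxybenzoic acid) | COc1cc(C(=O)O)cc(OC)c1O | starting material
3 | dimer phenol, 2,6-dimethoxy-4-(2,4,6-trimethoxyphenoxy)phenol (rings A and B) | COc1cc(OC)c(Oc2cc(OC)c(O)c(OC)c2)c(OC)c1 | intermediate
4 | trimer phenol, 4-[2,6-dimethoxy-4-(2,4,6-trimethoxyphenoxy)phenoxy]-2,6-dimethoxyphenol (rings A to C) | COc1cc(OC)c(Oc2cc(OC)c(Oc3cc(OC)c(O)c(OC)c3)c(OC)c2)c(OC)c1 | intermediate
5 | tetramer phenol, 4-{4-[2,6-dimethoxy-4-(2,4,6-trimethoxyphenoxy)phenoxy]-2,6-dimethoxyphenoxy}-2,6-dimethoxyphenol (rings A to D) | COc1cc(OC)c(Oc2cc(OC)c(Oc3cc(OC)c(Oc4cc(OC)c(O)c(OC)c4)c(OC)c3)c(OC)c2)c(OC)c1 | intermediate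
6 | 4-bromo-2,6-dimethoxyphenol | COc1cc(Br)cc(OC)c1O | starting material
7 | 5-iodo-1,2,3-trimethoxybenzene | COc1cc(I)cc(OC)c1OC | starting material
8 | 5-bromo-1,3-dimethoxy-2-(3,4,5-trimethoxyphenoxy)benzene (rings E and F) | COc1cc(Br)cc(OC)c1Oc1cc(OC)c(OC)c(OC)c1 | intermediate
9 | tetradecamethyl ether of the target (rings A to F, all hydroxyls as methyl ethers) | COc1cc(OC)c(Oc2cc(OC)c(Oc3cc(OC)c(Oc4cc(OC)c(Oc5cc(OC)c(Oc6cc(OC)c(OC)c(OC)c6)c(OC)c5)c(OC)c4)c(OC)c3)c(OC)c2)c(OC)c1 | intermediate
10 | CNP0187343.0, 5-{4-[4-(4-{2,6-dihydroxy-4-(2,4,6-trihydroxyphenoxy)phenoxy}-2,6-dihydroxyphenoxy)-2,6-dihydroxyphenoxy]-2,6-dihydroxyphenoxy}benzene-1,2,3-triol | Oc1cc(O)c(Oc2cc(O)c(Oc3cc(O)c(Oc4cc(O)c(Oc5cc(O)c(Oc6cc(O)c(O)c(O)c6)c(O)c5)c(O)c4)c(O)c3)c(O)c2)c(O)c1 | target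

## Step count and least certain steps

Total step count: 4. Longest linear sequence: 3 steps (step 1, step 3, step 4; or step 2, step 3, step 4).

**Key step (step 1).** Most likely to go wrong: loss of chain-length control and chain scrambling. Growth is statistical, so material is spread over neighbouring homologues that are laborious to separate. Over-oxidation of a chain end followed by capture of traces of water at its para carbon would clip terminal rings off and redistribute the chains.
Fallback (sets out from 1 and 6, returns at 5): the chain is built one ring at a time by known copper chemistry. 6 is O-benzylated (BnBr, K2CO3, acetone) to 2-(benzyloxy)-5-bromo-1,3-dimethoxybenzene F1. Ullmann coupling of 1 with F1 (CuI, picolinic acid, K3PO4, DMSO, 110 °C) should give dimer benzyl ether F2, and hydrogenolysis (H2, Pd/C, EtOAc) then gives 3 as an isolated compound. The same two operations lead through trimer benzyl ether F3 to 4 and through tetramer benzyl ether F4 to 5. Seven steps replace one, but each ether bond is made singly and chain length is unambiguous.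

**Step 3.** Most likely to go wrong: stalling of the copper cycle. The phenoxide of 5 is large and flanked by two methoxy groups, so its coupling may be slow enough for hydrodebromination of 8 and oxidative degradation of the phenoxide by traces of oxygen to take over.
Fallback (sets out from 8 and 5, returns at 9): metal-free aryne O-arylation, in which the electrophile is small and highly reactive. 8 is hydroxylated (Pd2(dba)3, t-BuXPhos, KOH, dioxane/H2O, 100 °C) to 3,5-dimethoxy-4-(3,4,5-trimethoxyphenoxy)phenol F6. NBS (1.0 equiv, MeCN, −40 °C) should brominate the more activated phenol ring ortho to the hydroxyl, giving 2-bromo-3,5-dimethoxy-4-(3,4,5-trimethoxyphenoxy)phenol F7. Hexamethyldisilazane converts it into trimethylsilyl ether F8. n-BuLi (THF, −78 °C) brings about bromine–lithium exchange and migration of silicon from oxygen to carbon, giving the lithium salt of C-silyl phenol F9, which is trapped with Tf2O as silyl triflate F10. CsF in MeCN at 20 °C releases aryne F11 in the presence of 5. The methoxy group on E-3 directs the phenoxide oxygen to the remote aryne carbon E-1, and protonation at E-2 gives 9.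

**Step 4.** Most likely to go wrong: incomplete ether cleavage and oxidative loss during isolation. Partly demethylated borates may precipitate before all fourteen methyl groups have gone, and the free polyphenol is oxidised by air on any neutral or basic contact.
Fallback (sets out from 9, returns at 10): after the BBr3 treatment the crude polyphenol is not purified but acetylated at once (Ac2O, pyridine, DMAP) to tetradecaacetate F12. F12 is stable to air and can be purified on silica, where under-demethylated material should separate. Acid methanolysis (AcCl in MeOH, 20 °C, Ar) then releases 10 without any basic stage.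

**Step 2.** Most likely to go wrong: erosion of the iodide-over-bromide selectivity. Once 6 is nearly consumed, the bromide of 8 may begin to arylate the remaining phenoxide, giving over-arylated ethers.
Fallback (sets out from 6, returns at 8): Chan–Lam coupling of 6 with (3,4,5-trimethoxyphenyl)boronic acid F5 (Cu(OAc)2 (20 mol %), pyridine, 4 Å MS, CH2Cl2, air, 20 °C), under which aryl bromides are inert. The price is exposure of the electron-rich phenol to divalent copper and air, which is why this is not the first choice.

## Further compounds

F1 | step 1 | 2-(benzyloxy)-5-bromo-1,3-dimethoxybenzene | COc1cc(Br)cc(OC)c1OCc1ccccc1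
F2 | step 1 | dimer benzyl ether (benzyl ether of 3) | COc1cc(OC)c(Oc2cc(OC)c(OCc3ccccc3)c(OC)c2)c(OC)c1
F3 | step 1 | trimer benzyl ether (benzyl ether of 4) | COc1cc(OC)c(Oc2cc(OC)c(Oc3cc(OC)c(OCc4ccccc4)c(OC)c3)c(OC)c2)c(OC)c1
F4 | step 1 | tetramer benzyl ether (benzyl ether of 5) | COc1cc(OC)c(Oc2cc(OC)c(Oc3cc(OC)c(Oc4cc(OC)c(OCc5ccccc5)c(OC)c4)c(OC)c3)c(OC)c2)c(OC)c1
F5 | step 2 | (3,4,5-trimethoxyphenyl)boronic acid | COc1cc(B(O)O)cc(OC)c1OC
F6 | step 3 | 3,5-dimethoxy-4-(3,4,5-trimethoxyphenoxy)phenol | COc1cc(O)cc(OC)c1Oc1cc(OC)c(OC)c(OC)c1
F7 | step 3 | 2-bromo-3,5-dimethoxy-4-(3,4,5-trimethoxyphenoxy)phenol | COc1cc(O)c(Br)c(OC)c1Oc1cc(OC)c(OC)c(OC)c1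
F8 | step 3 | [2-bromo-3,5-dimethoxy-4-(3,4,5-trimethoxyphenoxy)phenoxy]trimethylsilane | COc1cc(O[Si](C)(C)C)c(Br)c(OC)c1Oc1cc(OC)c(OC)c(OC)c1
F9 | step 3 | 3,5-dimethoxy-4-(3,4,5-trimethoxyphenoxy)-2-(trimethylsilyl)phenol (formed as its lithium salt) | COc1cc(O)c([Si](C)(C)C)c(OC)c1Oc1cc(OC)c(OC)c(OC)c1
F10 | step 3 | 3,5-dimethoxy-4-(3,4,5-trimethoxyphenoxy)-2-(trimethylsilyl)phenyl trifluoromethanesulfonate | COc1cc(OS(=O)(=O)C(F)(F)F)c([Si](C)(C)C)c(OC)c1Oc1cc(OC)c(OC)c(OC)c1
F11 | step 3 | 3,5-dimethoxy-4-(3,4,5-trimethoxyphenoxy)benzyne (aryne between E-1 and E-2) | COC1=C(Oc2cc(OC)c(OC)c(OC)c2)C(OC)=CC#C1
F12 | step 4 | tetradecaacetate of 10 | CC(=O)Oc1cc(OC(C)=O)c(Oc2cc(OC(C)=O)c(Oc3cc(OC(C)=O)c(Oc4cc(OC(C)=O)c(Oc5cc(OC(C)=O)c(Oc6cc(OC(C)=O)c(OC(C)=O)c(OC(C)=O)c6)c(OC(C)=O)c5)c(OC(C)=O)c4)c(OC(C)=O)c3)c(OC(C)=O)c2)c(OC(C)=O)c1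
A1 | alternative 1 | target with position 1 of ring A and position 4 of ring F as methyl ethers | COc1cc(O)c(Oc2cc(O)c(Oc3cc(O)c(Oc4cc(O)c(Oc5cc(O)c(Oc6cc(O)c(OC)c(O)c6)c(O)c5)c(O)c4)c(O)c3)c(O)c2)c(O)c1
A2 | alternative 1 | dodeca-aldehyde hexamer (formyl on positions 3 and 5 of every ring, position 1 of ring A and position 4 of ring F as methyl ethers) | COc1cc(C=O)c(Oc2cc(C=O)c(Oc3cc(C=O)c(Oc4cc(C=O)c(Oc5cc(C=O)c(Oc6cc(C=O)c(OC)c(C=O)c6)c(C=O)c5)c(C=O)c4)c(C=O)c3)c(C=O)c2)c(C=O)c1
A3 | alternative 1 | 2-fluoro-5-hydroxybenzene-1,3-dicarbaldehyde | O=Cc1cc(O)cc(C=O)c1F
A4 | alternative 2 | hexamer with ring C as 3-hydroxy-5-ethoxy, all other hydroxyls as methyl ethers | COc1cc(OC)c(Oc2cc(OC)c(Oc3cc(O)c(Oc4cc(OC)c(Oc5cc(OC)c(Oc6cc(OC)c(OC)c(OC)c6)c(OC)c5)c(OC)c4)c(OCC)c3)c(OC)c2)c(OC)c1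
A5 | alternative 2 | 4-aryloxy-3-ethoxycyclobut-2-en-1-one carrying rings D to F (racemic at the sp3 ring carbon) | CCOC1=CC(=O)C1Oc1cc(OC)c(Oc2cc(OC)c(Oc3cc(OC)c(OC)c(OC)c3)c(OC)c2)c(OC)c1
A6 | alternative 2 | ethynyl ether of dimer phenol 3 | C#COc1c(OC)cc(Oc2c(OC)cc(OC)cc2OC)cc1OC
A7 | alternative 3 | hexamer with ring E as 3,5-dihydroxy-2,6-bis(methoxycarbonyl), other rings as methyl ethers | COc1cc(OC)c(Oc2cc(OC)c(Oc3cc(OC)c(Oc4cc(OC)c(Oc5c(C(=O)OC)c(O)c(Oc6cc(OC)c(OC)c(OC)c6)c(O)c5C(=O)OC)c(OC)c4)c(OC)c3)c(OC)c2)c(OC)c1
A8 | alternative 3 | dimethyl (E)-3-aryloxypent-2-enedioate carrying rings A to D | COC(=O)C/C(Oc1c(OC)cc(Oc2c(OC)cc(Oc3c(OC)cc(Oc4c(OC)cc(OC)cc4OC)cc3OC)cc2OC)cc1OC)=C\C(=O)OC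
A9 | alternative 3 | dimethyl 2-(3,4,5-trimethoxyphenoxy)malonate | COC(=O)C(Oc1cc(OC)c(OC)c(OC)c1)C(=O)OC
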